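**Plan**

- Retrosynthetic cuts: C7–C8 (closure of the carbocycle), C6–C7 and C5=C6 (two one-carbon units), C13–C14 (fragment union), and, in a bicyclic precursor, the C5–C14 bond and the O–C4 bond.
- Enabling feature: the oxane O–C4–C3–C2–C1–C15 with its cis C5 and C14 arms is a 1,8-cineole (2-oxabicyclo[2.2.2]octane) that lacks the C5–C14 bridge, so C1–C5, C14, C15 and three methyl groups are the skeleton of (R)-carvone.
- Forward: carvone is hydrated and reduced, selenoetherification closes the oxane as the bicycle (first ring), selenoxide elimination and ozonolysis cut C5–C14, and a C3/C5 p-methoxybenzylidene acetal tells the two arms apart.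
- The C14 arm is joined as its sulfone to a C8–C13 allylic bromide from 6-methylhept-5-en-2-one; the C5 arm is kept as a vinyl group and hydroformylated late to the C7 aldehyde; the 14-membered carbocycle (second ring) closes last by a Nozaki–Hiyama–Kishi reaction at C7–C8.
- Stereochemistry: C1 from (R)-carvone, C3 from the 1,3-cis-selective Luche reduction, C4 from the tethered closure, 11E from SeO2 oxidation of the E-methyl group, C7 from CBS reduction of the macrocyclic enone.

Key step: step 3

Remark: locants C1–C15 are those of the target (C1 ring-fusion CH, C3 CHOAc, C4 CMe–O, C7 CHOH, C8 C=CH2, C11=C12, C15 CMe2–O) and are used for every intermediate.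
Assumption: the ring closure in step 21 is taken to give both C7 epimers; they converge at enone 42 and C7 is set in step 23.

Step 1
Reactants: 1 (R)-(−)-carvone; 2 water
Product: 3 (5R)-5-(2-hydroxypropan-2-yl)-2-methylcyclohex-2-en-1-one (8-hydroxycarvotanacetone)
Conditions: 50% aq. H2SO4, 0 °C → rt; NaHCO3 work-up
Reagents that add atoms: water, O
Why: Acid-catalysed Markovnikov hydration of the isopropenyl group through the tertiary cation gives the tertiary alcohol (the future C15–O) while the enone and the C1 stereocentre stay untouched at low temperature.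

Step 2
Reactants: 3 8-hydroxycarvotanacetone
Product: 4 (1R,5R)-5-(2-hydroxypropan-2-yl)-2-methylcyclohex-2-en-1-ol (8-hydroxy-cis-carveol)
Conditions: NaBH4, CeCl3·7H2O, MeOH, −20 °C
Reagents that add atoms: none
Why: Luche reduction: the cerium-activated carbonyl is reduced 1,2 by axial hydride delivery to the half-chair that keeps the C1 side chain equatorial, which places the new C3 hydroxyl cis to that side chain (3R).

Step 3
Reactants: 4 8-hydroxy-cis-carveol; 5 phenylselenenyl chloride
Product: 6 2-hydroxy-6-phenylseleno-1,8-cineole (1,3,3-trimethyl-7-(phenylselanyl)-2-oxabicyclo[2.2.2]octan-6-ol; C3–OH syn and C5–SePh anti to the ether bridge)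
Conditions: PhSeCl, K2CO3, CH2Cl2, −78 → 0 °C
Reagents that add atoms: phenylselenenyl chloride, Cl[Se]c1ccccc1
Why: PhSe+ adds reversibly to the C4=C5 alkene of 4 and only the seleniranium ion on the face opposite the C1 carbinol arm can be opened intramolecularly, the C15 tertiary hydroxyl attacking C4 with inversion so that O–C4 and C5–Se form anti to each other. The closest known reaction type is the selenoetherification of α-terpineol-type alkenols to 1,8-cineoles. The oxane O–C15–C1–C2–C3–C4 closes in a 6-exo opening of the seleniranium ion (6-endo as seen from the O–C15–C1–C14–C5–C4 ring) through the boat conformer with the C1 arm axial, which gives the 2-oxabicyclo[2.2.2]octane. C4 is set by the tether, since the oxygen can only arrive on the face of the C1 arm, and C5 by the anti opening, while C1 and C3 are carried over from 4. The step needs attack at the more substituted C4 instead of closure at C5 to the five-membered pinol-type ether, which the tertiary cation character at the methyl-bearing C4 secures, and the C3 hydroxyl is a spectator because it could only close a three- or four-membered ring. Solid K2CO3 takes up HCl so that the allylic carbinol is not ionised.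

Step 4
Reactants: 6 2-hydroxy-6-phenylseleno-1,8-cineole
Product: 8 bicyclic alkenol (1,3,3-trimethyl-2-oxabicyclo[2.2.2]oct-7-en-6-ol; C5=C14 alkene; C3–OH syn to the ether bridge), via selenoxide 7 (not isolated)
Conditions: 30% H2O2, pyridine, CH2Cl2, 0 → 25 °C
Reagents that add atoms: none
Why: Selenoxide syn-elimination: C4 is a quaternary bridgehead, so the only β-hydrogen is the C14–H eclipsed with the C5–Se bond in the rigid bicycle and the C5=C14 alkene is the sole product expected.

Step 5
Reactants: 8 bicyclic alkenol; 9 ozone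
Product: 11 triol (2S,3R,5S)-2,5-bis(hydroxymethyl)-2,6,6-trimethyloxan-3-ol (C5H2OH on C4 cis to C14H2OH on C1; C3–OH trans to the C4 arm), via ozonide 10 (not isolated)
Conditions: O3, CH2Cl2, −78 °C; then NaBH4, MeOH, −78 → 20 °C
Reagents that add atoms: ozone, [O-][O+]=O
Why: Ozonolysis with reductive borohydride work-up cuts the C5=C14 bridge and takes both termini straight to the alcohols, so that no enolisable C14 aldehyde is left to epimerise C1 and the two arms stay cis on the oxane.

Step 6
Reactants: 11 triol; 12 4-methoxybenzaldehyde dimethyl acetal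
Product: 13 O3,O5-(4-methoxybenzylidene) acetal of 11 (trans-fused 1,3-dioxane, aryl equatorial; C14–OH free)
Conditions: p-MeOC6H4CH(OMe)2, PPTS (cat.), CH2Cl2, rt
Reagents that add atoms: 4-methoxybenzaldehyde dimethyl acetal, COC(OC)c1ccc(OC)cc1
Why: Acid-catalysed transacetalisation under thermodynamic control: only O3 and O5 form a 1,3-diol that can close a six-membered dioxane, whereas O14 would need a seven- or nine-membered acetal, so C14–OH alone stays free.

Step 7
Reactants: 13 benzylidene acetal; 14 iodine
Product: 15 C14 iodide of 13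
Conditions: I2, PPh3, imidazole, CH2Cl2, 0 °C → rt
Reagents that add atoms: iodine, II
Why: Appel-type iodination: the only free hydroxyl is activated as its alkoxyphosphonium salt and displaced by iodide at the primary C14 while imidazole buffers the acetal.

Step 8
Reactants: 15 C14 iodide; 16 sodium benzenesulfinate
Product: 17 C14 phenyl sulfone (benzylidene acetal retained)
Conditions: PhSO2Na, Bu4NI (cat.), DMF, 70 °C
Reagents that add atoms: sodium benzenesulfinate, [Na+].[O-]S(=O)c1ccccc1
Why: SN2 S-alkylation of the ambident sulfinate by the soft primary iodide in a dipolar aprotic solvent gives the sulfone that will carry the C14 carbanion.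

Step 9
Reactants: 17 C14 phenyl sulfone
Product: 18 [3-(4-methoxybenzyloxy)-2,6,6-trimethyl-5-(phenylsulfonylmethyl)oxan-2-yl]methanol (C3–OPMB; C5–OH free)
Conditions: DIBAL-H, CH2Cl2, −78 → 0 °C; aq. potassium sodium tartrate
Reagents that add atoms: none
Why: Regioselective reductive opening of a 4-methoxybenzylidene acetal: aluminium binds the less hindered primary O5 (assisted by the neighbouring ring oxygen), the C–O5 bond breaks and hydride quenches the oxocarbenium ion, which leaves the PMB group on the secondary O3 and frees C5–OH.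

Step 10
Reactants: 18 C5 alcohol
Product: 19 3-(4-methoxybenzyloxy)-2,6,6-trimethyl-5-(phenylsulfonylmethyl)oxane-2-carbaldehyde (C5 aldehyde)
Conditions: DMP, CH2Cl2, rt
Reagents that add atoms: none
Why: Dess–Martin oxidation of the neopentyl primary alcohol under neutral conditions gives an aldehyde without α-hydrogen (C4 is quaternary), which can neither epimerise nor eliminate the β-OPMB group.

Step 11
Reactants: 19 C5 aldehyde; 20 methyltriphenylphosphonium bromide
Product: 21 2-ethenyl-3-(4-methoxybenzyloxy)-2,6,6-trimethyl-5-(phenylsulfonylmethyl)oxane (C5=C6 vinyl on C4)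
Conditions: Ph3PCH3Br (in excess over base), KHMDS, THF, −78 → 0 °C
Reagents that add atoms: methyltriphenylphosphonium bromide, [Br-].C[P+](c1ccccc1)(c1ccccc1)c1ccccc1
Why: Wittig methylenation of the non-enolisable aldehyde turns C5 into the C5=C6 vinyl group, a base- and reduction-stable mask for the later C7 aldehyde, and keeping the base in deficit leaves no amide to form the C14 sulfonyl carbanion, which could add back to C5.

Step 12
Reactants: 22 6-methylhept-5-en-2-one; 23 ethylene glycol
Product: 24 2-methyl-2-(4-methylpent-3-en-1-yl)-1,3-dioxolane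
Conditions: HOCH2CH2OH, p-TsOH (cat.), benzene, reflux with azeotropic removal of water
Reagents that add atoms: ethylene glycol, OCCO
Why: Acid-catalysed ketalisation masks the C8 ketone for the carbanion and dissolving-metal steps.

Step 13
Reactants: 24 dioxolane; 25 tert-butyl hydroperoxide
Product: 26 (2E)-2-methyl-5-(2-methyl-1,3-dioxolan-2-yl)pent-2-en-1-ol
Conditions: SeO2 (cat.), t-BuOOH, CH2Cl2, 0 °C → rt
Reagents that add atoms: tert-butyl hydroperoxide, CC(C)(C)OO (oxygen relayed by catalytic SeO2)
Why: SeO2-catalysed allylic oxidation (ene reaction then [2,3]-sigmatropic shift) attacks the E-methyl group of the trisubstituted alkene, which fixes the later C11=C12 bond as E and gives the C13 alcohol.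

Step 14
Reactants: 26 allylic alcohol; 27 carbon tetrabromide
Product: 28 2-[(3E)-5-bromo-4-methylpent-3-en-1-yl]-2-methyl-1,3-dioxolane
Conditions: CBr4, PPh3, CH2Cl2, −20 → 0 °C
Reagents that add atoms: carbon tetrabromide, BrC(Br)(Br)Br
Why: Appel bromination: SN2 displacement of the alkoxyphosphonium ion at the primary allylic carbon under neutral conditions keeps the E-alkene and the ketal.

Step 15
Reactants: 21 vinyl sulfone; 28 allylic bromide
Product: 30 coupled sulfone (C13–C14 bond formed; PhSO2 on C14 as both epimers; C8 dioxolane; C3–OPMB; C4 vinyl), via lithiated sulfone 29 (not isolated)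
Conditions: n-BuLi, THF, −78 °C; then 28, −78 → −20 °C
Reagents that add atoms: allylic bromide 28, CC1(CC/C=C(\C)CBr)OCCO1
Why: Alkylation of an α-sulfonyl carbanion: the lithiated C14 sulfone displaces the primary allylic bromide in an SN2 reaction that forms C13–C14 and keeps the E geometry, and the new C14 centre is removed in the next step.

Step 16
Reactants: 30 coupled sulfone; 2 water
Product: 32 C8 methyl ketone (C3–OPMB; C4 vinyl; C14 now CH2), via desulfonylated ketal 31 (not isolated)
Conditions: Na(Hg) (6%), Na2HPO4, MeOH–THF, −20 °C; then PPTS, acetone–H2O, 50 °C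
Reagents that add atoms: water, O
Why: Reductive desulfonylation by electron transfer from sodium amalgam cleaves the C14–S bond without moving the homoallylic C11=C12 alkene or touching the vinyl group, and mild acid transketalisation then frees the C8 ketone while the PMB ether and the tertiary allylic ring ether survive.

Step 17
Reactants: 32 methyl ketone; 33 N-(5-chloropyridin-2-yl)bis(trifluoromethanesulfonimide)
Product: 35 C8 enol triflate (1-alken-2-yl triflate; C3–OPMB; C4 vinyl), via lithium enolate 34 (not isolated)
Conditions: LDA, THF, −78 °C (ketone added to base); then the triflimide 33, −78 → 0 °C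
Reagents that add atoms: N-(5-chloropyridin-2-yl)bis(trifluoromethanesulfonimide), FC(F)(F)S(=O)(=O)N(c1ccc(Cl)cn1)S(=O)(=O)C(F)(F)F
Why: Kinetic enolisation and O-triflation: irreversible deprotonation by LDA at −78 °C takes the less hindered methyl proton and the terminal enolate is trapped on oxygen as the alkenyl triflate needed for the ring closure.

Step 18
Reactants: 35 enol triflate
Product: 36 C3 alcohol (enol triflate and vinyl group retained)
Conditions: DDQ, CH2Cl2–pH 7 buffer, 0 °C
Reagents that add atoms: none
Why: Oxidative PMB ether cleavage: DDQ oxidises the electron-rich benzylic position to an oxocarbenium ion that water hydrolyses, which frees C3–OH without touching the alkenes or the enol triflate.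

Step 19
Reactants: 36 C3 alcohol; 37 acetic anhydride
Product: 38 C3 acetate (C4 vinyl; C8 enol triflate)
Conditions: Ac2O, Et3N, DMAP (cat.), CH2Cl2, rt
Reagents that add atoms: acetic anhydride, CC(=O)OC(C)=O
Why: DMAP-catalysed acylation (acylpyridinium transfer) esterifies the hindered secondary C3–OH before any C7 carbonyl exists, so that no C3–O/C7 lactol can form.

Step 20
Reactants: 38 C3 acetate; 39 carbon monoxide
Product: 40 C7 aldehyde (C4–CH2CH2CHO; C3–OAc; C8 enol triflate)
Conditions: Rh(acac)(CO)2 (cat.), Xantphos, CO/H2 (1:1, 10 bar), toluene, 70 °C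
Reagents that add atoms: carbon monoxide, [C-]#[O+]
Why: Rh-catalysed linear-selective hydroformylation: the vinyl group sits on the fully substituted C4, so it cannot isomerise and only the terminal Rh–alkyl can form, CO insertion then giving the C7 aldehyde, while the trisubstituted alkene and the enol triflate are expected to be inert.

Step 21
Reactants: 40 C7 aldehyde
Product: 41 macrocyclic allylic alcohol (14-membered ring; C7–OH as both epimers; C8 exocyclic methylene; C3–OAc)
Conditions: CrCl2 (excess), NiCl2 (cat.), DMF, 25 °C, slow addition, 2 mM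
Reagents that add atoms: none
Why: Nozaki–Hiyama–Kishi reaction: Ni(0) inserts into the C8–OTf bond, transmetallation gives an alkenylchromium(III) species that adds only to the aldehyde (the acetate is tolerated), and high dilution favours the 14-membered ring.

Step 22
Reactants: 41 macrocyclic allylic alcohol
Product: 42 macrocyclic enone (C7 ketone conjugated to the C8 methylene)
Conditions: DMP, CH2Cl2, 0 °C → rt
Reagents that add atoms: none
Why: Dess–Martin oxidation of the allylic alcohol removes the uncontrolled C7 centre and gives the α-methylene ketone without base, so that neither the acetate nor the enone is exposed to conjugate addition.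

Step 23
Reactants: 42 macrocyclic enone
Product: 43 target CNP0202897.1, (1R,3R,4S,7R,11E)-4,15-epoxy-7-hydroxycembra-8(19),11-dien-3-yl acetate
Conditions: (S)-2-methyl-CBS-oxazaborolidine, catecholborane, toluene, −78 °C
Reagents that add atoms: none
Why: CBS reduction: with the (S)-oxazaborolidine the α-branched alkenyl group C8 acts as the large substituent and C6H2 as the small one, so hydride from the coordinated borane should reach the Si face of the C7 ketone and give the 7R alcohol, and catecholborane at −78 °C leaves the acetate and the alkenes alone.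

**Compound list**

1 | (R)-(−)-carvone | CC1=CC[C@H](CC1=O)C(C)=C | starting material
2 | water | O | starting material
3 | (5R)-5-(2-hydroxypropan-2-yl)-2-methylcyclohex-2-en-1-one | CC1=CC[C@H](CC1=O)C(C)(C)O | intermediate
4 | (1R,5R)-5-(2-hydroxypropan-2-yl)-2-methylcyclohex-2-en-1-ol (8-hydroxy-cis-carveol) | C1=C(C)[C@H](O)C[C@@H](C1)C(C)(C)O | intermediate
5 | phenylselenenyl chloride | Cl[Se]c1ccccc1 | starting material
6 | 2-hydroxy-6-phenylseleno-1,8-cineole (OH syn, SePh anti to the ether bridge) | C[C@@]12OC(C)(C)[C@@H](C[C@H]1O)C[C@H]2[Se]c1ccccc1 | intermediate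
7 | selenoxide of 6 | C[C@@]12OC(C)(C)[C@@H](C[C@H]1O)C[C@H]2[Se](=O)c1ccccc1 | intermediate
8 | 1,3,3-trimethyl-2-oxabicyclo[2.2.2]oct-7-en-6-ol (OH syn to the ether bridge) | C[C@@]12OC(C)(C)[C@@H](C[C@H]1O)C=C2 | intermediate
9 | ozone | [O-][O+]=O | starting material
10 | secondary ozonide of 8 (both faces possible at the two acetal carbons) | C[C@@]12OC(C)(C)[C@@H](C[C@H]1O)C3OOC2O3 | intermediate
11 | (2S,3R,5S)-2,5-bis(hydroxymethyl)-2,6,6-trimethyloxan-3-ol | C[C@@]1(CO)OC(C)(C)[C@@H](C[C@H]1O)CO | intermediate
12 | 4-methoxybenzaldehyde dimethyl acetal | COC(OC)c1ccc(OC)cc1 | starting material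
13 | O3,O5-(4-methoxybenzylidene) acetal of 11, C14–OH free | COc1ccc(cc1)[C@H]2OC[C@]3(C)OC(C)(C)[C@H](CO)C[C@H]3O2 | intermediate
14 | iodine | II | starting material
15 | C14 iodide of 13 | COc1ccc(cc1)[C@H]2OC[C@]3(C)OC(C)(C)[C@H](CI)C[C@H]3O2 | intermediate
16 | sodium benzenesulfinate | [Na+].[O-]S(=O)c1ccccc1 | starting material
17 | C14 phenyl sulfone of 13 | COc1ccc(cc1)[C@H]2OC[C@]3(C)OC(C)(C)[C@H](CS(=O)(=O)c4ccccc4)C[C@H]3O2 | intermediate
18 | [3-(4-methoxybenzyloxy)-2,6,6-trimethyl-5-(phenylsulfonylmethyl)oxan-2-yl]methanol | C[C@@]1(CO)OC(C)(C)[C@@H](C[C@H]1OCc2ccc(OC)cc2)CS(=O)(=O)c3ccccc3 | intermediate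
19 | 3-(4-methoxybenzyloxy)-2,6,6-trimethyl-5-(phenylsulfonylmethyl)oxane-2-carbaldehyde | C[C@@]1(C=O)OC(C)(C)[C@@H](C[C@H]1OCc2ccc(OC)cc2)CS(=O)(=O)c3ccccc3 | intermediate
20 | methyltriphenylphosphonium bromide | [Br-].C[P+](c1ccccc1)(c1ccccc1)c1ccccc1 | starting material
21 | 2-ethenyl-3-(4-methoxybenzyloxy)-2,6,6-trimethyl-5-(phenylsulfonylmethyl)oxane | C[C@@]1(C=C)OC(C)(C)[C@@H](C[C@H]1OCc2ccc(OC)cc2)CS(=O)(=O)c3ccccc3 | intermediate
22 | 6-methylhept-5-en-2-one | CC(=O)CCC=C(C)C | starting material
23 | ethylene glycol | OCCO | starting material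
24 | 2-methyl-2-(4-methylpent-3-en-1-yl)-1,3-dioxolane | CC(C)=CCCC1(C)OCCO1 | intermediate
25 | tert-butyl hydroperoxide | CC(C)(C)OO | starting material
26 | (2E)-2-methyl-5-(2-methyl-1,3-dioxolan-2-yl)pent-2-en-1-ol | CC1(CC/C=C(\C)CO)OCCO1 | intermediate
27 | carbon tetrabromide | BrC(Br)(Br)Br | starting material
28 | 2-[(3E)-5-bromo-4-methylpent-3-en-1-yl]-2-methyl-1,3-dioxolane | CC1(CC/C=C(\C)CBr)OCCO1 | intermediate
29 | C14-lithiated sulfone from 21 | C[C@@]1(C=C)OC(C)(C)[C@@H](C[C@H]1OCc2ccc(OC)cc2)C([Li])S(=O)(=O)c3ccccc3 | intermediate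
30 | coupled sulfone (PhSO2 on C14, both epimers; C8 dioxolane) | C[C@@]1(C=C)OC(C)(C)[C@@H](C[C@H]1OCc2ccc(OC)cc2)C(C/C(C)=C/CCC3(C)OCCO3)S(=O)(=O)c4ccccc4 | intermediate
31 | desulfonylated C8 dioxolane | C[C@@]1(C=C)OC(C)(C)[C@@H](C[C@H]1OCc2ccc(OC)cc2)CC/C(C)=C/CCC3(C)OCCO3 | intermediate
32 | C8 methyl ketone (C3–OPMB, C4 vinyl) | C[C@@]1(C=C)OC(C)(C)[C@@H](C[C@H]1OCc2ccc(OC)cc2)CC/C(C)=C/CCC(C)=O | intermediate
33 | N-(5-chloropyridin-2-yl)bis(trifluoromethanesulfonimide) | FC(F)(F)S(=O)(=O)N(c1ccc(Cl)cn1)S(=O)(=O)C(F)(F)F | starting material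
34 | terminal lithium enolate of 32 | C[C@@]1(C=C)OC(C)(C)[C@@H](C[C@H]1OCc2ccc(OC)cc2)CC/C(C)=C/CCC(=C)O[Li] | intermediate
35 | C8 enol triflate (C3–OPMB, C4 vinyl) | C[C@@]1(C=C)OC(C)(C)[C@@H](C[C@H]1OCc2ccc(OC)cc2)CC/C(C)=C/CCC(=C)OS(=O)(=O)C(F)(F)F | intermediate
36 | C3 alcohol (C4 vinyl, C8 enol triflate) | C[C@@]1(C=C)OC(C)(C)[C@@H](C[C@H]1O)CC/C(C)=C/CCC(=C)OS(=O)(=O)C(F)(F)F | intermediate
37 | acetic anhydride | CC(=O)OC(C)=O | starting material
38 | C3 acetate (C4 vinyl, C8 enol triflate) | C[C@@]1(C=C)OC(C)(C)[C@@H](C[C@H]1OC(C)=O)CC/C(C)=C/CCC(=C)OS(=O)(=O)C(F)(F)F | intermediate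
39 | carbon monoxide | [C-]#[O+] | starting material
40 | C7 aldehyde (C3–OAc, C8 enol triflate) | C[C@@]1(CCC=O)OC(C)(C)[C@@H](C[C@H]1OC(C)=O)CC/C(C)=C/CCC(=C)OS(=O)(=O)C(F)(F)F | intermediate
41 | macrocyclic allylic alcohol, C7 epimers | C=C1CC/C=C(\C)CC[C@@H]2C[C@@H](OC(C)=O)[C@](C)(CCC1O)OC2(C)C | intermediate
42 | macrocyclic C7 enone | C=C1CC/C=C(\C)CC[C@@H]2C[C@@H](OC(C)=O)[C@](C)(CCC1=O)OC2(C)C | intermediate
43 | CNP0202897.1, (1R,3R,4S,7R,11E)-4,15-epoxy-7-hydroxycembra-8(19),11-dien-3-yl acetate | C=C1CC/C=C(\C)CC[C@@H]2C[C@@H](OC(C)=O)[C@](C)(CC[C@H]1O)OC2(C)C | target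

**Step count and risks**

Total step count: 23. Longest linear sequence: 20 steps (steps 1–11 and 15–23 from (R)-carvone); steps 12–14 make the C8–C13 bromide.

Steps most likely to fail:

1. Step 21 (ring closure). At the dilution a 14-membered ring needs, insertion of nickel into the enol triflate may be slow, so that intermolecular coupling and reduction or pinacol coupling of the aldehyde take over. The fallback closes the ring with CO as the C7 carbon; it sets out from acetate 38 and comes back at enone 42. 9-BBN would add to the C5=C6 vinyl group of 38 to give the B-alkyl-9-BBN borane F1, used without isolation. Slow addition of F1 to Pd(PPh3)4 and K3PO4 under CO would bring about a carbonylative B-alkyl Suzuki–Miyaura coupling with the C8 enol triflate, which forms C6–C7 and C7–C8 and leaves the ketone of 42. Steps 20–22 would then fall away. The macrocyclic variant of this coupling is less well precedented than the ring closure it replaces.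

2. Step 20 (hydroformylation). Insertion of the rhodium hydride into the vinyl group on the fully substituted C4 may be slow, so that hydrogenation of the alkene or oxidative addition of the enol triflate competes. The fallback adds C7 by olefination instead of by CO; it sets out from 38 and comes back at aldehyde 40. Hydroboration with 9-BBN to the borane F1 and oxidation with sodium perborate would give the C6 primary alcohol F2, and Dess–Martin oxidation the C6 aldehyde F3. A Wittig reaction with methoxymethylenetriphenylphosphorane at −78 °C (low temperature because F3 is a β-alkoxy aldehyde) would give the methyl enol ether F4. Its hydrolysis with Hg(OAc)2 in aqueous THF would give 40.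

3. Step 3 (key step). Chloride may capture the seleniranium ion, or the tertiary hydroxyl may close at C5 to the five-membered ether, and HCl may ionise the allylic C3 carbinol. The fallback makes the same O–C4 bond by opening an epoxide instead of a seleniranium ion, as is known for α-terpineol epoxide; it sets out from diol 4 and comes back at alkenol 8. TBSCl and imidazole would silylate only the secondary hydroxyl to give the silyl ether F5. mCPBA would epoxidise the face opposite the OTBS group and the C1 arm to give the epoxide F6. Camphorsulfonic acid would make the tertiary hydroxyl open the epoxide at C4 with inversion to give the cineole alcohol F7 (C5–OH anti to the ether bridge). Syn-dehydration with methyl N-(triethylammoniosulfonyl)carbamate would give the bicyclic alkene silyl ether F8, and Bu4NF would free 8.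

Further compounds

F1 | step 21 | B-alkyl-9-BBN borane from 38 (boron on C6) | C[C@@]1(CCB2C3CCCC2CCC3)OC(C)(C)[C@@H](C[C@H]1OC(C)=O)CC/C(C)=C/CCC(=C)OS(=O)(=O)C(F)(F)F
F2 | step 20 | C6 primary alcohol (C4–CH2CH2OH; C3–OAc; C8 enol triflate) | C[C@@]1(CCO)OC(C)(C)[C@@H](C[C@H]1OC(C)=O)CC/C(C)=C/CCC(=C)OS(=O)(=O)C(F)(F)F
F3 | step 20 | C6 aldehyde (C4–CH2CHO) | C[C@@]1(CC=O)OC(C)(C)[C@@H](C[C@H]1OC(C)=O)CC/C(C)=C/CCC(=C)OS(=O)(=O)C(F)(F)F
F4 | step 20 | C6=C7 methyl enol ether (E/Z) | C[C@@]1(CC=COC)OC(C)(C)[C@@H](C[C@H]1OC(C)=O)CC/C(C)=C/CCC(=C)OS(=O)(=O)C(F)(F)F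
F5 | step 3 | C3 tert-butyldimethylsilyl ether of diol 4 | C1=C(C)[C@H](O[Si](C)(C)C(C)(C)C)C[C@@H](C1)C(C)(C)O
F6 | step 3 | 4,5-epoxide of F5 (epoxide anti to OTBS and to the C1 arm) | C[C@@]12O[C@@H]1C[C@H](C[C@H]2O[Si](C)(C)C(C)(C)C)C(C)(C)O
F7 | step 3 | cineole alcohol (C5–OH anti to the ether bridge; C3–OTBS) | C[C@@]12OC(C)(C)[C@@H](C[C@H]1O[Si](C)(C)C(C)(C)C)C[C@H]2O
F8 | step 3 | tert-butyldimethylsilyl ether of alkenol 8 | C[C@@]12OC(C)(C)[C@@H](C[C@H]1O[Si](C)(C)C(C)(C)C)C=C2
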